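## The problem

Target 23 is a γ-butyrolactone (O1, C2 carbonyl, C3, C4, C5) with an exocyclic E-configured 4-hydroxy-3-methoxybenzylidene on C3 and a 3,4-dimethoxybenzyl group on C4; no rings are fused, and both arenes hang from the lactone by one-carbon links. C4 (R) is the only stereocentre, so nothing in the molecule can direct it, and its configuration has to come from a reagent or a catalyst. The second stereo-element is the alkene, whose aryl group must lie anti to the carbonyl (E); this is decided when the C3=CH bond is made. The two elements interact, because once the benzylidene is in place base can move the double bond into the ring (C3=C4) and erase C4. The stereocentre should therefore be secured first, and the alkene introduced late and under mild conditions. The free phenol is acidic and would turn an aldehyde partner into an unreactive phenoxide, the lactone does not tolerate strong nucleophiles or hydrides, and the veratryl ring is sensitive to electrophiles and oxidants. The enabling feature is that C4 sits between C3, a plain CH2 in a saturated precursor, and C5, an oxygen-bearing CH2. The bonds C3–C4 and O1–C5 are exactly those a ketene two-carbon unit (C2–C3) makes on the β- and α-carbons of an (E)-alkenyl sulfoxide, leaving sulfur on C5 and two chlorines on C3 (all removable by reduction) while chirality passes from sulfur to C4.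

## Retrosynthesis

**23 from 22.** The last bond cut is the phenolic O–Si bond. Carrying the phenol as its tert-butyldimethylsilyl ether 22 keeps the acidic proton out of the enolate and elimination steps. The forward reaction only has to cleave an aryl silyl ether without touching the enoate.

**22 from 16 and 18.** The exocyclic C3=CH bond is cut (aldol addition to 20, then elimination through mesylate 21). This removes the most base-sensitive element and leaves two simple pieces: lactone 16, which has one stereocentre and no alkene, and aldehyde 18, one step from vanillin 17. Cutting inside the ring instead (C2–C3 or C2–O1) would keep the alkene through more steps. The forward reaction must give the E isomer and must not move the alkene into the ring.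

**16 from 15 and 13.** No skeletal bond is cut. Sulfur is put back on C5 (15) and two chlorines on C3 (13). This functional-group addition costs two reductions in the forward sense but turns 16 into the direct product of a ring-forming, stereocentre-forming step. The forward reductions must leave C4 untouched, which they do because C4 is neither α to the carbonyl nor a leaving-group carbon.

**13 from 8 and 10.** The C3–C4 and O1–C5 bonds are cut together. This takes the lactone back to an acyclic (S,E)-alkenyl sulfoxide 8 and dichloroketene 10, made in the flask from trichloroacetyl chloride 9, and it trades the carbon stereocentre for a sulfur stereocentre that can be bought in pure form. Against an enolate alkylation or a conjugate addition at C4, this cut builds the ring and the stereocentre in one operation. The forward reaction must transfer chirality from sulfur to C4 with high fidelity and must acylate oxygen, not carbon.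

**8 from 4 and 5.** The S–C(sp2) bond is cut to (E)-alkenyl iodide 4 and menthyl sulfinate 5 (Andersen synthesis). The sulfur stereocentre then comes from a commercial, crystalline reagent, and the alkene geometry from the iodide. The forward reaction must proceed with inversion at sulfur and retention of alkene geometry.

**4 from 2, and 2 from 1.** The C–I bond is traced to terminal alkyne 2 by hydrozirconation and iodination, which fixes the E geometry. The sp3–sp bond of 2 is cut to benzyl chloride 1 and an ethynyl nucleophile. Both forward steps must avoid base-induced migration of the skipped unsaturation into conjugation with the arene.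

## Roads not taken

**Alternative 1:** The cut is at C3–C4 and at the CH2–aryl bond of the C4 side chain, in an open chain. The forward key step is a palladium-catalysed three-component conjunctive coupling (Pd(OAc)2 with a chiral ferrocenyl bisphosphine). An alkenyl group carrying the pre-formed benzylidene migrates from boron to carbon while the dimethoxyphenyl group is delivered to the vinyl terminus, giving allylic boronate A1.
- Merits: the stereocentre is set by a catalyst, the alkene geometry is fixed before the stereocentre exists, and three fragments are joined at once.
- Weak points: no ring is closed and C5 is missing. A one-carbon Matteson homologation at a secondary allylic boron centre, oxidation, unmasking and oxidation of the allylic silyl ether, lactonisation and removal of a second silyl group must follow, at least five operations. A1 is also prone to 1,3-boron shift and protodeboronation.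
- Comparison: this road is better in being catalytic in chirality and in never needing a late elimination. The chosen plan sets against this a single step that closes the lactone and sets C4 from an off-the-shelf enantiopure sulfinate, and a much shorter path after the key step.

**Alternative 2:** The cut is at C2–C3 and C2–O1. The forward key step is cyclocarbonylation of homopropargylic alcohol A2 with PdCl2(PPh3)2/SnCl2 under CO. Syn addition across the alkyne closes the lactone and gives the E-benzylidene directly as silyl ether A3, which is the same compound as 22.
- Merits: the alkene geometry follows from the mechanism, the ring and the alkene form together, and only a desilylation remains.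
- Weak points: the step creates no stereocentre. The propargylic, α-branched stereocentre of A2 has to be built separately, typically by auxiliary alkylation, reduction, oxidation, alkyne homologation of an epimerisable aldehyde and arylation. The electron-rich aryl alkyne may also give the six-membered lactone or the regioisomeric hydropalladation product.
- Comparison: this road is clearly better for the alkene geometry and avoids base at the end. The chosen plan sets against it a stereocentre that costs no extra steps, since it arises in the ring-forming step, and an aldol–elimination sequence known to favour the E isomer in this lactone class, with an olefination fallback.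

**Alternative 3:** The cut is at C3–C4 alone. The forward key step is intramolecular carbene insertion of diazoacetate A4, catalysed by the chiral dirhodium carboxamidate Rh2(4R-MPPIM)4, into the homobenzylic C–H bond. It closes the lactone and sets C4, giving A5, which is the same compound as 16.
- Merits: it is the shortest way to the lactone, about three steps from the parent alcohol against six in the chosen plan, and it is catalytic in chirality.
- Weak points: the catalyst is specialised and its configuration must be matched to the (R)-lactone. A diazo ester has to be made and handled. The electron-rich ring invites benzylic insertion to the six-membered lactone and aromatic cycloaddition. Enantioselectivity depends on catalyst discrimination between two enantiotopic hydrogens, not on a stereospecific transfer.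
- Comparison: this road is shorter and more atom-economical. The chosen plan sets against it commercial reagents only, optical purity fixed by a crystalline sulfinate and passed on stereospecifically, and no competing C–H sites. The steps after the lactone would be identical on both roads.

Key step: step 4

Assumption: the sense of sulfur-to-carbon transfer in step 4 is taken from the chair model with p-tolyl pseudo-equatorial, not from a recorded assignment. It would be checked by comparing the sign of rotation of 16 with that recorded for the (R)-lactone. C5 of 13–15 is drawn 4,5-trans, although either C5 epimer would serve; 14, 20 and 21 are carried as mixtures at their unmarked centre.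

## Route

Step 1
Reactants: 1 4-(chloromethyl)-1,2-dimethoxybenzene (3,4-dimethoxybenzyl chloride)
Product: 2 1,2-dimethoxy-4-(prop-2-yn-1-yl)benzene
Conditions: HC≡CMgBr (2 equiv), CuCl (cat.), THF, 0 °C to 50 °C
Reagents that add atoms: ethynylmagnesium bromide, C#C[Mg]Br
Why: Copper-catalysed sp3–sp cross-coupling of a benzylic chloride with an acetylide Grignard reagent; the excess of ethynyl reagent suppresses a second benzylation of the product acetylide and the moderate temperature limits propargyl-to-allene isomerisation.

Step 2
Reactants: 2 1,2-dimethoxy-4-(prop-2-yn-1-yl)benzene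
Product: 4 4-[(E)-3-iodoprop-2-en-1-yl]-1,2-dimethoxybenzene, via alkenylzirconocene chloride 3 (not isolated)
Conditions: Cp2Zr(H)Cl, THF, rt, dark; then I2, 0 °C
Reagents that add atoms: iodine, II
Why: Hydrozirconation adds Zr–H syn across the terminal alkyne with zirconium on the terminal carbon, and iodinolysis of the C–Zr bond goes with retention, so only the E-iodide should form; the neutral medium leaves the skipped benzylic CH2 in place.

Step 3
Reactants: 4 4-[(E)-3-iodoprop-2-en-1-yl]-1,2-dimethoxybenzene; 5 (1S,2R,5S)-menthyl (R)-p-toluenesulfinate
Product: 8 (S,E)-3-(3,4-dimethoxyphenyl)prop-1-enyl p-tolyl sulfoxide, via alkenyllithium 6 (not isolated), via alkenylmagnesium bromide 7 (not isolated)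
Conditions: t-BuLi (2 equiv), Et2O, −78 °C; MgBr2·OEt2; then added to 5, toluene/THF, −78 to −40 °C
Reagents that add atoms: none
Why: Iodine–lithium exchange and transmetalation to magnesium keep the E geometry; in the Andersen sulfoxide synthesis the alkenyl Grignard reagent displaces menthoxide at sulfur with clean inversion, so the (R)-sulfinate should give the (S)-sulfoxide. Inverse addition at low temperature guards against a second attack at sulfur and against deprotonation of the γ-CH2.

Step 4
Reactants: 8 (S,E)-3-(3,4-dimethoxyphenyl)prop-1-enyl p-tolyl sulfoxide; 9 trichloroacetyl chloride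
Product: 13 (4S,5S)-3,3-dichloro-4-(3,4-dimethoxybenzyl)-5-(p-tolylthio)oxolan-2-one, via dichloroketene 10 (not isolated), via vinyloxysulfonium enolate 11 (not isolated), via thionium carboxylate 12 (not isolated)
Conditions: Cl3CCOCl (slow addition), Zn–Cu couple, THF, −45 °C to 0 °C
Reagents that add atoms: none
Why: Zinc reduces 9 to dichloroketene 10, whose central carbon is attacked by the sulfinyl oxygen of 8 to give vinyloxysulfonium enolate 11; a [3,3] shift then joins the CCl2 terminus to the alkene carbon remote from sulfur (C3–C4), breaks the S–O bond and leaves thionium carboxylate 12, which collapses to 13. The closest known reaction type is the ketene lactonisation of alkenyl sulfoxides (an additive Pummerer or sulfonium-Claisen process), established for (E)-3-arylprop-1-enyl p-tolyl sulfoxides. The single new ring, the γ-lactone, closes by 5-exo-trig attack of the carboxylate oxygen on the thionium carbon (O1–C5). C4 is controlled by the sulfur stereocentre through a chair-like six-membered transition state with p-tolyl pseudo-equatorial, the sulfur lone pair pseudo-axial and the E-alkene substituent equatorial; for (S)-sulfur this exposes the alkene face that gives (4S) in 13, which is (R) by descriptor once chlorine and sulfur are removed. C5 is set by the C4 benzyl group, the carboxylate adding anti to it (4,5-trans), and this centre is erased in step 6. The step needs acylation at oxygen in preference to [2+2] addition to the alkene or attack on the arene; the substrate secures this because the sulfinyl oxygen is its only strong nucleophile and the alkene is electron-poor. It also needs the sigmatropic shift to outrun deprotonation of the benzylic CH2, which its intramolecular course, slow ketene generation and low temperature should ensure.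

Step 5
Reactants: 13 (4S,5S)-3,3-dichloro-4-(3,4-dimethoxybenzyl)-5-(p-tolylthio)oxolan-2-one
Product: 15 (4R,5S)-4-(3,4-dimethoxybenzyl)-5-(p-tolylthio)oxolan-2-one, via monochloro lactone 14 (not isolated)
Conditions: Zn dust, AcOH, rt
Reagents that add atoms: none
Why: Zinc reduces the α-chloro carbonyl C–Cl bonds one after the other through zinc enolates that acetic acid protonates; the thioacetal carbon and the aryl ethers are inert to zinc, and C4 is untouched because the enolate has no β-leaving group (the descriptor changes from S to R only because C3 loses rank).

Step 6
Reactants: 15 (4R,5S)-4-(3,4-dimethoxybenzyl)-5-(p-tolylthio)oxolan-2-one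
Product: 16 (R)-4-(3,4-dimethoxybenzyl)oxolan-2-one
Conditions: Raney Ni (W-2), EtOH, rt
Reagents that add atoms: none
Why: Hydrogenolytic desulfurisation of the S,O-acetal C–S bond on Raney nickel; C4 is not involved, so the configuration set in step 4 should be carried into the lactone unchanged.

Step 7
Reactants: 17 vanillin (4-hydroxy-3-methoxybenzaldehyde)
Product: 18 4-[(tert-butyldimethylsilyl)oxy]-3-methoxybenzaldehyde
Conditions: TBSCl, imidazole, DMF, rt
Reagents that add atoms: tert-butyldimethylsilyl chloride, CC(C)(C)[Si](C)(C)Cl
Why: Standard silylation of a phenol; the silyl ether removes the acidic proton that would quench the enolate and would convert the aldehyde into an unreactive phenoxide in step 8.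

Step 8
Reactants: 16 (R)-4-(3,4-dimethoxybenzyl)oxolan-2-one; 18 4-[(tert-butyldimethylsilyl)oxy]-3-methoxybenzaldehyde
Product: 20 (3S,4R)-3-[{4-[(tert-butyldimethylsilyl)oxy]-3-methoxyphenyl}(hydroxy)methyl]-4-(3,4-dimethoxybenzyl)oxolan-2-one (carbinol epimers), via lithium enolate 19 (not isolated)
Conditions: LiN(SiMe3)2, THF, −78 °C; then 18, −78 °C; NH4Cl (aq)
Reagents that add atoms: none
Why: Lithium enolate aldol addition; the aldehyde should approach C3 anti to the C4 benzyl group to give the 3,4-trans adduct, and the carbinol configuration does not matter because that carbon becomes sp2 in step 9.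

Step 9
Reactants: 20 (3S,4R)-3-[{4-[(tert-butyldimethylsilyl)oxy]-3-methoxyphenyl}(hydroxy)methyl]-4-(3,4-dimethoxybenzyl)oxolan-2-one
Product: 22 (3E,4R)-3-{4-[(tert-butyldimethylsilyl)oxy]-3-methoxybenzylidene}-4-(3,4-dimethoxybenzyl)oxolan-2-one, via mesylate 21 (not isolated)
Conditions: MsCl, Et3N, CH2Cl2, 0 °C; then DBU, rt
Reagents that add atoms: none
Why: Mesylation followed by E1cB elimination through the lactone enolate; the E isomer, with the aryl ring remote from the carbonyl oxygen, is the one this sequence is known to favour for α-arylidene-β-benzyl lactones. Short exposure to DBU at room temperature should not move the alkene into the ring, so C4 is kept.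

Step 10
Reactants: 22 (3E,4R)-3-{4-[(tert-butyldimethylsilyl)oxy]-3-methoxybenzylidene}-4-(3,4-dimethoxybenzyl)oxolan-2-one
Product: 23 (3E,4R)-4-(3,4-dimethoxybenzyl)-3-(4-hydroxy-3-methoxybenzylidene)oxolan-2-one
Conditions: Bu4NF, AcOH, THF, 0 °C
Reagents that add atoms: none
Why: Fluoride cleaves the aryl O–Si bond; buffering with acetic acid keeps the liberated phenoxide from adding to the enoate or shifting the alkene, so the E geometry and C4 should persist.

## Compound list

1 | 4-(chloromethyl)-1,2-dimethoxybenzene (3,4-dimethoxybenzyl chloride) | COc1ccc(CCl)cc1OC | starting material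
2 | 1,2-dimethoxy-4-(prop-2-yn-1-yl)benzene | COc1ccc(CC#C)cc1OC | intermediate
3 | chlorobis(cyclopentadienyl)[(E)-3-(3,4-dimethoxyphenyl)prop-1-en-1-yl]zirconium | COc1ccc(C/C=C/[Zr](Cl)(C2C=CC=C2)C2C=CC=C2)cc1OC | intermediate
4 | 4-[(E)-3-iodoprop-2-en-1-yl]-1,2-dimethoxybenzene | COc1ccc(C/C=C/I)cc1OC | intermediate
5 | (1S,2R,5S)-menthyl (R)-p-toluenesulfinate | Cc1ccc(cc1)[S@](=O)O[C@H]1C[C@@H](C)CC[C@@H]1C(C)C | starting material
6 | [(E)-3-(3,4-dimethoxyphenyl)prop-1-en-1-yl]lithium | [Li]/C=C/Cc1ccc(OC)c(OC)c1 | intermediate
7 | [(E)-3-(3,4-dimethoxyphenyl)prop-1-en-1-yl]magnesium bromide | Br[Mg]/C=C/Cc1ccc(OC)c(OC)c1 | intermediate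
8 | (S,E)-3-(3,4-dimethoxyphenyl)prop-1-enyl p-tolyl sulfoxide | Cc1ccc(cc1)[S@@](=O)/C=C/Cc1ccc(OC)c(OC)c1 | intermediate
9 | trichloroacetyl chloride | O=C(Cl)C(Cl)(Cl)Cl | starting material
10 | dichloroketene | O=C=C(Cl)Cl | intermediate
11 | (S)-(2,2-dichloro-1-oxidoethenyloxy)[(E)-3-(3,4-dimethoxyphenyl)prop-1-enyl](p-tolyl)sulfonium (vinyloxysulfonium enolate) | Cc1ccc(cc1)[S@@+](OC([O-])=C(Cl)Cl)/C=C/Cc1ccc(OC)c(OC)c1 | intermediate
12 | (3S)-2,2-dichloro-3-(3,4-dimethoxybenzyl)-4-(p-tolylsulfonio)but-3-enoate (thionium carboxylate) | [O-]C(=O)C(Cl)(Cl)[C@@H](Cc1ccc(OC)c(OC)c1)C=[S+]c1ccc(C)cc1 | intermediate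
13 | (4S,5S)-3,3-dichloro-4-(3,4-dimethoxybenzyl)-5-(p-tolylthio)oxolan-2-one | O=C1O[C@@H](Sc2ccc(C)cc2)[C@H](Cc2ccc(OC)c(OC)c2)C1(Cl)Cl | intermediate
14 | (4S,5S)-3-chloro-4-(3,4-dimethoxybenzyl)-5-(p-tolylthio)oxolan-2-one (C3 epimers) | O=C1O[C@@H](Sc2ccc(C)cc2)[C@H](Cc2ccc(OC)c(OC)c2)C1Cl | intermediate
15 | (4R,5S)-4-(3,4-dimethoxybenzyl)-5-(p-tolylthio)oxolan-2-one | O=C1O[C@@H](Sc2ccc(C)cc2)[C@H](Cc2ccc(OC)c(OC)c2)C1 | intermediate
16 | (R)-4-(3,4-dimethoxybenzyl)oxolan-2-one | O=C1C[C@@H](Cc2ccc(OC)c(OC)c2)CO1 | intermediate
17 | vanillin (4-hydroxy-3-methoxybenzaldehyde) | COc1cc(C=O)ccc1O | starting material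
18 | 4-[(tert-butyldimethylsilyl)oxy]-3-methoxybenzaldehyde | COc1cc(C=O)ccc1O[Si](C)(C)C(C)(C)C | intermediate
19 | lithium (R)-4-(3,4-dimethoxybenzyl)-4,5-dihydrofuran-2-olate (lithium enolate of 16) | [Li]OC1=C[C@@H](Cc2ccc(OC)c(OC)c2)CO1 | intermediate
20 | (3S,4R)-3-[{4-[(tert-butyldimethylsilyl)oxy]-3-methoxyphenyl}(hydroxy)methyl]-4-(3,4-dimethoxybenzyl)oxolan-2-one (carbinol epimers) | O=C1OC[C@H](Cc2ccc(OC)c(OC)c2)[C@H]1C(O)c3ccc(O[Si](C)(C)C(C)(C)C)c(OC)c3 | intermediate
21 | {4-[(tert-butyldimethylsilyl)oxy]-3-methoxyphenyl}[(3S,4R)-4-(3,4-dimethoxybenzyl)-2-oxooxolan-3-yl]methyl methanesulfonate (epimers at the mesylate carbon) | O=C1OC[C@H](Cc2ccc(OC)c(OC)c2)[C@H]1C(OS(C)(=O)=O)c3ccc(O[Si](C)(C)C(C)(C)C)c(OC)c3 | intermediate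
22 | (3E,4R)-3-{4-[(tert-butyldimethylsilyl)oxy]-3-methoxybenzylidene}-4-(3,4-dimethoxybenzyl)oxolan-2-one | COc1cc(/C=C2/C(=O)OC[C@@H]2Cc2ccc(OC)c(OC)c2)ccc1O[Si](C)(C)C(C)(C)C | intermediate
23 | (3E,4R)-4-(3,4-dimethoxybenzyl)-3-(4-hydroxy-3-methoxybenzylidene)oxolan-2-one | COc1cc(/C=C2/C(=O)OC[C@@H]2Cc2ccc(OC)c(OC)c2)ccc1O | target

## Step count and risks

Total step count: 10. Longest linear sequence: 9 steps (1 to 23 through steps 1–6 and 8–10); step 7 is a one-step side branch.

**Step 4 (key step).** The most likely failure is incomplete or reversed facial selectivity in the [3,3] shift. The chair with p-tolyl pseudo-equatorial has to be clearly preferred over the arrangement with p-tolyl pseudo-axial; if it is not, chirality transfer is eroded or runs opposite to the model. A second risk is loss of material through deprotonation of the benzylic CH2 in the acylated sulfonium stage or through ketene oligomerisation.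

The fallback reaches lactone 16 without the sulfoxide and sets out from benzyl chloride 1. The sodium enolate of the known imide (R)-4-benzyl-3-(4-tert-butoxy-4-oxobutanoyl)oxazolidin-2-one F1 (NaN(SiMe3)2, THF, −78 °C) would be alkylated with 1 (NaI cat.) anti to the auxiliary benzyl group. This Evans alkylation would give tert-butyl (3R)-4-[(4R)-4-benzyl-2-oxooxazolidin-3-yl]-3-(3,4-dimethoxybenzyl)-4-oxobutanoate F2. LiBH4 in wet Et2O would cleave the auxiliary reductively to tert-butyl (3R)-4-(3,4-dimethoxyphenyl)-3-(hydroxymethyl)butanoate F3. TsOH in warm toluene would then close F3 to 16, where the route is rejoined at step 8.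

**Step 3.** The likely failures are migration of the double bond into conjugation with the arene (deprotonation of the doubly activated γ-CH2 by the alkenylmetal or by menthoxide) and partial loss of configuration at sulfur through a second organometallic attack on the sulfoxide.

The fallback sets out from alkyne 2 and installs sulfur before the alkene geometry. Deprotonation with EtMgBr and reaction with 5 in toluene would give (R)-3-(3,4-dimethoxyphenyl)prop-1-ynyl p-tolyl sulfoxide F4. This has the same spatial arrangement at sulfur as 8; the descriptor differs only because alkynyl outranks p-tolyl. Trans-hydroalumination directed by the sulfinyl group (LiAlH4, THF, −90 °C) would then give the E-alkene and return to 8.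

**Step 9.** The likely failures are formation of an E/Z mixture in the elimination and base-induced migration of the alkene into the ring on prolonged contact with DBU, which would erase C4.

The fallback sets out from lactone 16 and forms the alkene by olefination. Phosphorylation of the enolate (LiN(iPr)2, ClP(O)(OEt)2, with 1,3-phosphorus shift of the enol phosphate) would give diethyl [(4S)-4-(3,4-dimethoxybenzyl)-2-oxooxolan-3-yl]phosphonate F5. Its C4 has the same spatial arrangement as in 16; the descriptor changes because phosphorus raises the rank of C3. Horner–Wadsworth–Emmons reaction with 18 (NaH, THF, 0 °C) would return to 22.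

**Step 1.** The likely failures are base-induced isomerisation of the skipped aryl propyne to the allene or the conjugated internal alkyne, and a second benzylation of the product acetylide.

The fallback sets out from 1 with a capped alkyne. Copper-catalysed coupling with (trimethylsilyl)ethynylmagnesium bromide (CuBr, THF) would give [3-(3,4-dimethoxyphenyl)prop-1-yn-1-yl]trimethylsilane F6, which cannot form an acetylide. Buffered desilylation (Bu4NF, AcOH, THF) would return to 2.

## Further compounds

F1 | step 4 | (R)-4-benzyl-3-(4-tert-butoxy-4-oxobutanoyl)oxazolidin-2-one | CC(C)(C)OC(=O)CCC(=O)N1[C@H](Cc2ccccc2)COC1=O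
F2 | step 4 | tert-butyl (3R)-4-[(4R)-4-benzyl-2-oxooxazolidin-3-yl]-3-(3,4-dimethoxybenzyl)-4-oxobutanoate | CC(C)(C)OC(=O)C[C@@H](Cc1ccc(OC)c(OC)c1)C(=O)N1[C@H](Cc2ccccc2)COC1=O
F3 | step 4 | tert-butyl (3R)-4-(3,4-dimethoxyphenyl)-3-(hydroxymethyl)butanoate | CC(C)(C)OC(=O)C[C@@H](Cc1ccc(OC)c(OC)c1)CO
F4 | step 3 | (R)-3-(3,4-dimethoxyphenyl)prop-1-ynyl p-tolyl sulfoxide | Cc1ccc(cc1)[S@@](=O)C#CCc1ccc(OC)c(OC)c1
F5 | step 9 | diethyl [(4S)-4-(3,4-dimethoxybenzyl)-2-oxooxolan-3-yl]phosphonate (C3 epimers) | CCOP(=O)(OCC)C1C(=O)OC[C@@H]1Cc2ccc(OC)c(OC)c2
F6 | step 1 | [3-(3,4-dimethoxyphenyl)prop-1-yn-1-yl]trimethylsilane | COc1ccc(CC#C[Si](C)(C)C)cc1OC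
A1 | alternative 1 | tert-butyl{[(2E,3R)-4-(3,4-dimethoxyphenyl)-2-{3-methoxy-4-[(triisopropylsilyl)oxy]benzylidene}-3-(4,4,5,5-tetramethyl-1,3,2-dioxaborolan-2-yl)butyl]oxy}dimethylsilane | COc1cc(/C=C(/CO[Si](C)(C)C(C)(C)C)[C@H](B2OC(C)(C)C(C)(C)O2)Cc2ccc(OC)c(OC)c2)ccc1O[Si](C(C)C)(C(C)C)C(C)C
A2 | alternative 2 | (2R)-4-{4-[(tert-butyldimethylsilyl)oxy]-3-methoxyphenyl}-2-(3,4-dimethoxybenzyl)but-3-yn-1-ol | OC[C@H](Cc1ccc(OC)c(OC)c1)C#Cc1ccc(O[Si](C)(C)C(C)(C)C)c(OC)c1
A3 | alternative 2 | (3E,4R)-3-{4-[(tert-butyldimethylsilyl)oxy]-3-methoxybenzylidene}-4-(3,4-dimethoxybenzyl)oxolan-2-one | COc1cc(/C=C2/C(=O)OC[C@@H]2Cc2ccc(OC)c(OC)c2)ccc1O[Si](C)(C)C(C)(C)C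
A4 | alternative 3 | 3-(3,4-dimethoxyphenyl)propyl diazoacetate | [N-]=[N+]=CC(=O)OCCCc1ccc(OC)c(OC)c1
A5 | alternative 3 | (R)-4-(3,4-dimethoxybenzyl)oxolan-2-one | O=C1C[C@@H](Cc2ccc(OC)c(OC)c2)CO1
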